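## Retrosynthetic overview

1. Feature: the target is a cis-fused bicycle in which a cyclopentane (C4–C5–C6–C7–C8) shares the C4–C8 bond with a cycloheptene (C1–C2–C3–C4–C8–C9–C10). Oxygenated C3 is bonded to quaternary C4, and the tertiary carbinol C7 is bonded to ring-fusion C8. C7 can therefore act as an oxocarbenium electrophile toward a C4=C8 alkene, and C3 as the carbinol that quenches the C4 cation by a 1,2-shift.
2. Endgame: the C9 aroyl ester by Mitsunobu inversion; the C3 ester from Luche reduction of a C1-methyl enone; that enone from the C3 ketone by two Saegusa–Ito oxidations around a cuprate addition.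
3. Key disconnection: C7–C8 (Prins) and C4–C5 (pinacol shift) in cycloheptenyl silyl ether 15.
4. 15 comes from enone 7 (cyclohepta-1,3-diene; C9 set by lipase resolution) and Grignard reagent 13 (isobutyryl chloride plus ethylene).
5. Ring order: the seven-membered ring is bought in; the five-membered ring is closed in the key step.

Key step: step 11

Remark on numbering: ring carbons are C1–C10 as in the target (C1 C-methyl alkene carbon, C2 alkene CH, C3 isovalerate carbinol, C4 quaternary C-methyl, C5 and C6 cyclopentane CH2, C7 isopropyl carbinol, C8 ring-fusion CH, C9 aroyloxy carbinol, C10 CH2). The same labels are used for the corresponding atoms of earlier intermediates, and β is the face of the C4 methyl group.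

Assumption: the lipase acetylates the (R)-enantiomer of 3 faster, as it does with smaller 4-hydroxycycloalkenones. If the preference were reversed, 4 would be obtained by methanolysis of the acetate instead.

## Route

Step 1
Reactants: 1 cyclohepta-1,3-diene
Product: 3 rac-4-hydroxycyclohept-2-en-1-one, via endoperoxide 2 (not isolated)
Conditions: O2, hν, tetraphenylporphyrin (cat.), CH2Cl2, 0 °C; then Et3N, 0 °C → rt
Reagents that add atoms: dioxygen, O=O
Why: Singlet oxygen adds across the cyclic 1,3-diene in a [4+2] cycloaddition, and triethylamine then opens the meso endoperoxide by the Kornblum–DeLaMare rearrangement to the γ-hydroxy enone, racemic at C9.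

Step 2
Reactants: 3 rac-4-hydroxycyclohept-2-en-1-one
Product: 4 (S)-4-hydroxycyclohept-2-en-1-one
Conditions: Burkholderia cepacia lipase, vinyl acetate, t-BuOMe, rt, to about half conversion
Reagents that add atoms: none
Why: Lipase-catalysed kinetic resolution by irreversible transesterification: the (R)-alcohol should be acetylated faster, as the empirical rule for secondary alcohols predicts, so the (S)-alcohol (the C9 stereocentre) remains.

Step 3
Reactants: 4 (S)-4-hydroxycyclohept-2-en-1-one
Product: 5 (S)-4-(triisopropylsilyloxy)cyclohept-2-en-1-one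
Conditions: TIPSOTf, 2,6-lutidine, CH2Cl2, 0 °C
Reagents that add atoms: triisopropylsilyl triflate, CC(C)[Si](C(C)C)(C(C)C)OS(=O)(=O)C(F)(F)F
Why: Silylation of the secondary alcohol with a silyl triflate and a hindered base; the bulky ether later shields one face of the ring.

Step 4
Reactants: 5 (S)-4-(triisopropylsilyloxy)cyclohept-2-en-1-one
Product: 6 (S)-2-iodo-4-(triisopropylsilyloxy)cyclohept-2-en-1-one
Conditions: I2, pyridine, CH2Cl2, 0 °C → rt
Reagents that add atoms: iodine, II
Why: α-Iodination of the enone by addition–elimination (pyridine adds to the β-carbon, the enolate is iodinated, pyridine leaves), a routine reaction of 4-silyloxy cycloalkenones.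

Step 5
Reactants: 6 (S)-2-iodo-4-(triisopropylsilyloxy)cyclohept-2-en-1-one
Product: 7 (S)-2-methyl-4-(triisopropylsilyloxy)cyclohept-2-en-1-one
Conditions: MeZnCl, Pd(PPh3)4 (5 mol %), THF/DMF, rt
Reagents that add atoms: methylzinc chloride, C[Zn]Cl
Why: Negishi coupling: zerovalent palladium inserts into the vinyl C–I bond and the zinc reagent transfers methyl, which gives the 2-methyl enone without touching the silyl ether.

Step 6
Reactants: 8 isobutyryl chloride; 9 ethylene
Product: 10 1-chloro-4-methylpentan-3-one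
Conditions: AlCl3, CH2Cl2, 0 °C → rt, ethylene stream
Reagents that add atoms: none
Why: Aliphatic Friedel–Crafts acylation: the acylium ion adds to ethylene and chloride captures the resulting cation to give the β-chloro ketone.

Step 7
Reactants: 10 1-chloro-4-methylpentan-3-one
Product: 11 3,3-bis(benzyloxy)-1-chloro-4-methylpentane
Conditions: BnOSiMe3 (2.5 equiv), TMSOTf (5 mol %), CH2Cl2, −78 → −20 °C; pyridine quench
Reagents that add atoms: benzyloxytrimethylsilane, C[Si](C)(C)OCc1ccccc1
Why: Noyori ketalisation: the silyl triflate activates the ketone and two benzyl silyl ethers deliver the benzyloxy groups irreversibly with loss of the disiloxane, under conditions too mild to eliminate HCl.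

Step 8
Reactants: 11 3,3-bis(benzyloxy)-1-chloro-4-methylpentane
Product: 12 3,3-bis(benzyloxy)-1-iodo-4-methylpentane
Conditions: NaI, NaHCO3, acetone, reflux
Reagents that add atoms: sodium iodide, [Na+].[I-]
Why: Finkelstein exchange (SN2 at the primary chloride, driven by precipitation of NaCl) gives the iodide needed for easy magnesium insertion.

Step 9
Reactants: 12 3,3-bis(benzyloxy)-1-iodo-4-methylpentane; 7 (S)-2-methyl-4-(triisopropylsilyloxy)cyclohept-2-en-1-one
Product: 14 (1S,4S)-1-[3,3-bis(benzyloxy)-4-methylpentyl]-2-methyl-4-(triisopropylsilyloxy)cyclohept-2-en-1-ol, via Grignard reagent 13 (not isolated)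
Conditions: Mg, Et2O/THF, rt; then added to 7 and anhydrous CeCl3, THF, −78 °C; pH 7 buffer
Reagents that add atoms: none
Why: Grignard formation and CeCl3-promoted 1,2-addition, which suppresses enolisation and conjugate addition at the hindered enone; the reagent should enter anti to the bulky C9 silyloxy group and so set C3 with the two oxygens cis, the syn adduct being a separable diastereomer.

Step 10
Reactants: 14 (1S,4S)-1-[3,3-bis(benzyloxy)-4-methylpentyl]-2-methyl-4-(triisopropylsilyloxy)cyclohept-2-en-1-ol
Product: 15 trimethylsilyl ether of 14 (C3–OSiMe3 and C9–OSi(i-Pr)3 cis; side chain on the opposite face)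
Conditions: N-(trimethylsilyl)imidazole, CH2Cl2, rt
Reagents that add atoms: N-(trimethylsilyl)imidazole, C[Si](C)(C)n1ccnc1
Why: Silylation of the tertiary alcohol with a neutral silyl donor, which leaves the acid-labile ketal intact and stops the hydroxy ketal from closing to a cyclic mixed ketal.

Step 11
Reactants: 15 trimethylsilyl ether of 14
Product: 16 cis-fused hydroazulen-3-one with 4β-methyl; 7β-benzyloxy; 7α-isopropyl; 8β-H; 9β-triisopropylsilyloxy (4R,7S,8S,9S)
Conditions: SnCl4 (1.5 equiv), CH2Cl2, −78 → −23 °C; aq NaHCO3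
Reagents that add atoms: none
Why: Tin tetrachloride removes one benzyloxy group from the ketal, the O-benzyl oxocarbenium carbon C7 is captured by C8 of the ring alkene (Prins), and the tertiary C4 cation is quenched when C5 moves from C3 to C4 under the push of the C3 silyloxy group, which leaves C3 as the ketone. The closest known reaction type is the pinacol-terminated Prins cyclisation of allylic silyl ethers that carry an acetal on the carbinol carbon, where a 6-endo cyclisation is followed by contraction of the new ring to an acylcyclopentane. The cyclopentane is thus closed in two stages: 6-endo-trig closure of the ring C3–C5–C6–C7–C8–C4 through a chair, then its contraction by the 1,2-shift. C8 is set by the tether, which reaches the alkene only from its own face, anti to the C9 silyloxy group (fixed in step 9); C4 is set by the suprafacial shift, which keeps C5 on that face and gives the cis fusion; C7 is set by the chair, with isopropyl equatorial and benzyloxy axial and hence cis to H8. The step needs attack at C8 rather than C4, which the C4 methyl group secures through the tertiary cation, and it needs C5 rather than ring carbon C2 to migrate. Only the known preference for contraction of the Prins ring favours C5 over C2, which the bridged cation holds axial and equally well aligned, so this choice is the main risk of the route.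

Step 12
Reactants: 16 cis-fused hydroazulen-3-one (7-benzyloxy; 9-silyloxy)
Product: 17 7β-hydroxy-7α-isopropyl-4β-methyl-9β-(triisopropylsilyloxy)-cis-hydroazulen-3-one
Conditions: H2 (1 atm), Pd(OH)2/C, EtOAc, rt
Reagents that add atoms: none
Why: Hydrogenolysis of the benzyl C–O bond on palladium frees the tertiary alcohol while no alkene is present; ketone and silyl ether are inert.

Step 13
Reactants: 17 7β-hydroxy hydroazulen-3-one
Product: 19 7β-(trimethylsilyloxy)-9β-(triisopropylsilyloxy)-cis-hydroazul-1-en-3-one, via bis-silyl enol ether 18 (not isolated)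
Conditions: TMSOTf (3 equiv), Et3N, CH2Cl2, 0 °C; then Pd(OAc)2 (1.1 equiv), MeCN, rt
Reagents that add atoms: trimethylsilyl triflate, C[Si](C)(C)OS(=O)(=O)C(F)(F)F
Why: Soft enolisation gives the only possible silyl enol ether (C4 is quaternary) and silylates the tertiary alcohol, and Saegusa–Ito oxidation (palladium enolate, β-hydride elimination) then gives the enone.

Step 14
Reactants: 19 hydroazul-1-en-3-one
Product: 21 1-methyl-7β-(trimethylsilyloxy)-9β-(triisopropylsilyloxy)-cis-hydroazul-1-en-3-one, via silyl enol ether 20 (not isolated)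
Conditions: Me2CuLi, Me3SiCl, THF, −78 °C; then Pd(OAc)2 (1.1 equiv), MeCN, rt
Reagents that add atoms: lithium dimethylcuprate, [Li+].C[Cu-]C
Why: Conjugate addition of the Gilman cuprate to the β-carbon C1 with in situ silyl trapping, followed by a second Saegusa–Ito oxidation that returns the C1=C2 bond; the C1 configuration of 20 is erased.

Step 15
Reactants: 21 1-methyl hydroazul-1-en-3-one
Product: 22 (3S)-allylic alcohol: 3α-hydroxy-1-methyl-7β-(trimethylsilyloxy)-9β-(triisopropylsilyloxy)-cis-hydroazul-1-ene
Conditions: NaBH4, CeCl3·7H2O, MeOH, −78 → −40 °C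
Reagents that add atoms: none
Why: Luche 1,2-reduction: in the preferred conformer C5 is axial and the C4 methyl equatorial on the seven-membered ring, so hydride should attack C3 from the β face and place the hydroxyl α, trans to the methyl group.

Step 16
Reactants: 22 (3S)-allylic alcohol; 23 isovaleryl chloride
Product: 24 3α-isovalerate of 22
Conditions: pyridine, DMAP (cat.), CH2Cl2, 0 °C → rt
Reagents that add atoms: none
Why: Acylation of the secondary allylic alcohol by the acid chloride under nucleophilic catalysis by DMAP; the silylated tertiary alcohol cannot react.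

Step 17
Reactants: 24 3α-isovalerate
Product: 25 3α-isovaleryloxy-7β,9β-diol (3S,4R,7S,8S,9S)
Conditions: HF·pyridine, pyridine, THF, 0 °C → rt
Reagents that add atoms: none
Why: Fluoride cleaves both Si–O bonds, and the buffered reagent spares the allylic ester and the tertiary alcohol.

Step 18
Reactants: 25 3α-isovaleryloxy-7β,9β-diol; 26 4-acetoxybenzoic acid
Product: 27 9α-(4-acetoxybenzoyloxy)-3α-isovaleryloxy-7β-ol (3S,4R,7S,8S,9R)
Conditions: PPh3, DIAD, toluene/THF, 0 °C → rt
Reagents that add atoms: none
Why: Mitsunobu esterification: the C9 oxyphosphonium ion is displaced by the carboxylate with inversion (SN2), which converts the β-alcohol into the α-ester of the target, while the tertiary C7 alcohol cannot be activated.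

Step 19
Reactants: 27 9α-(4-acetoxybenzoyloxy) diester
Product: 28 target CNP0086724.3
Conditions: pyrrolidine (1.5 equiv), CH2Cl2, 0 °C
Reagents that add atoms: none
Why: Chemoselective aminolysis: the aryl acetate is far more electrophilic than the two alkyl esters, so pyrrolidine unmasks only the phenol.

## Compound list

1 | cyclohepta-1,3-diene | C1=CC=CCCC1 | starting material
2 | 6,7-dioxabicyclo[3.2.2]non-8-ene | O1OC2C=CC1CCC2 | intermediate (not isolated)
3 | rac-4-hydroxycyclohept-2-en-1-one | O=C1C=CC(O)CCC1 | intermediate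
4 | (S)-4-hydroxycyclohept-2-en-1-one | O=C1C=C[C@@H](O)CCC1 | intermediate
5 | (S)-4-(triisopropylsilyloxy)cyclohept-2-en-1-one | O=C1C=C[C@@H](O[Si](C(C)C)(C(C)C)C(C)C)CCC1 | intermediate
6 | (S)-2-iodo-4-(triisopropylsilyloxy)cyclohept-2-en-1-one | O=C1C(I)=C[C@@H](O[Si](C(C)C)(C(C)C)C(C)C)CCC1 | intermediate
7 | (S)-2-methyl-4-(triisopropylsilyloxy)cyclohept-2-en-1-one | O=C1C(C)=C[C@@H](O[Si](C(C)C)(C(C)C)C(C)C)CCC1 | intermediate
8 | isobutyryl chloride | CC(C)C(=O)Cl | starting material
9 | ethylene | C=C | starting material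
10 | 1-chloro-4-methylpentan-3-one | CC(C)C(=O)CCCl | intermediate
11 | 3,3-bis(benzyloxy)-1-chloro-4-methylpentane | CC(C)C(CCCl)(OCc1ccccc1)OCc1ccccc1 | intermediate
12 | 3,3-bis(benzyloxy)-1-iodo-4-methylpentane | CC(C)C(CCI)(OCc1ccccc1)OCc1ccccc1 | intermediate
13 | [3,3-bis(benzyloxy)-4-methylpentyl]magnesium iodide | I[Mg]CCC(OCc1ccccc1)(OCc1ccccc1)C(C)C | intermediate (not isolated)
14 | (1S,4S)-1-[3,3-bis(benzyloxy)-4-methylpentyl]-2-methyl-4-(triisopropylsilyloxy)cyclohept-2-en-1-ol | C1CC[C@](O)(CCC(OCc2ccccc2)(OCc3ccccc3)C(C)C)C(C)=C[C@H]1O[Si](C(C)C)(C(C)C)C(C)C | intermediate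
15 | trimethylsilyl ether of 14 (key-step precursor) | C1CC[C@](O[Si](C)(C)C)(CCC(OCc2ccccc2)(OCc3ccccc3)C(C)C)C(C)=C[C@H]1O[Si](C(C)C)(C(C)C)C(C)C | intermediate
16 | (4R,7S,8S,9S)-7-benzyloxy-7-isopropyl-4-methyl-9-(triisopropylsilyloxy)-cis-hydroazulen-3-one | C1CC(=O)[C@]2(C)CC[C@](OCc3ccccc3)(C(C)C)[C@@H]2[C@@H](O[Si](C(C)C)(C(C)C)C(C)C)C1 | intermediate
17 | (4R,7S,8S,9S)-7-hydroxy-7-isopropyl-4-methyl-9-(triisopropylsilyloxy)-cis-hydroazulen-3-one | C1CC(=O)[C@]2(C)CC[C@](O)(C(C)C)[C@@H]2[C@@H](O[Si](C(C)C)(C(C)C)C(C)C)C1 | intermediate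
18 | 3,7-bis(trimethylsilyloxy)-2-ene (silyl enol ether of 17, C7–OSiMe3) | C1C=C(O[Si](C)(C)C)[C@]2(C)CC[C@](O[Si](C)(C)C)(C(C)C)[C@@H]2[C@@H](O[Si](C(C)C)(C(C)C)C(C)C)C1 | intermediate (not isolated)
19 | (4R,7S,8S,9S)-7-isopropyl-4-methyl-7-(trimethylsilyloxy)-9-(triisopropylsilyloxy)-cis-hydroazul-1-en-3-one | C1=CC(=O)[C@]2(C)CC[C@](O[Si](C)(C)C)(C(C)C)[C@@H]2[C@@H](O[Si](C(C)C)(C(C)C)C(C)C)C1 | intermediate
20 | 1-methyl-3,7-bis(trimethylsilyloxy)-2-ene (C1 epimers) | CC1C=C(O[Si](C)(C)C)[C@]2(C)CC[C@](O[Si](C)(C)C)(C(C)C)[C@@H]2[C@@H](O[Si](C(C)C)(C(C)C)C(C)C)C1 | intermediate (not isolated)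
21 | (4R,7S,8S,9S)-7-isopropyl-1,4-dimethyl-7-(trimethylsilyloxy)-9-(triisopropylsilyloxy)-cis-hydroazul-1-en-3-one | CC1=CC(=O)[C@]2(C)CC[C@](O[Si](C)(C)C)(C(C)C)[C@@H]2[C@@H](O[Si](C(C)C)(C(C)C)C(C)C)C1 | intermediate
22 | (3S,4R,7S,8S,9S)-3-ol of 21 | CC1=C[C@H](O)[C@]2(C)CC[C@](O[Si](C)(C)C)(C(C)C)[C@@H]2[C@@H](O[Si](C(C)C)(C(C)C)C(C)C)C1 | intermediate
23 | isovaleryl chloride | CC(C)CC(=O)Cl | starting material
24 | (3S,4R,7S,8S,9S)-3-isovalerate of 22 | CC1=C[C@H](OC(=O)CC(C)C)[C@]2(C)CC[C@](O[Si](C)(C)C)(C(C)C)[C@@H]2[C@@H](O[Si](C(C)C)(C(C)C)C(C)C)C1 | intermediate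
25 | (3S,4R,7S,8S,9S)-3-isovaleryloxy-7,9-diol | CC1=C[C@H](OC(=O)CC(C)C)[C@]2(C)CC[C@](O)(C(C)C)[C@@H]2[C@@H](O)C1 | intermediate
26 | 4-acetoxybenzoic acid | CC(=O)Oc1ccc(cc1)C(O)=O | starting material
27 | (3S,4R,7S,8S,9R)-9-(4-acetoxybenzoyloxy)-3-isovaleryloxy-7-ol | CC1=C[C@H](OC(=O)CC(C)C)[C@]2(C)CC[C@](O)(C(C)C)[C@@H]2[C@H](OC(=O)c2ccc(OC(C)=O)cc2)C1 | intermediate
28 | CNP0086724.3 | CC1=C[C@H](OC(=O)CC(C)C)[C@]2(C)CC[C@](O)(C(C)C)[C@@H]2[C@H](OC(=O)c2ccc(O)cc2)C1 | target

## Step count and risks

Total steps: 19. Longest linear sequence: 16 (steps 1–5 and 9–19, from cyclohepta-1,3-diene).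

**Step 11 (key step).** After the Prins closure the bridged cation may shift ring carbon C2 in place of tether carbon C5, contracting the seven-membered ring instead of the new six-membered ring; both bonds are aligned with the empty orbital and the competing shift relieves more strain. The O-benzyl oxocarbenium ion may also lose its benzyl group before it cyclises.
Fallback: a removable chlorine on C2 makes that carbon a poor migrating group. It sets out from enone 7. Kinetic enolate formation (LDA, THF, −78 °C) and chlorination with N-chlorosuccinimide should give (4S,7R)-7-chloro-2-methyl-4-(triisopropylsilyloxy)cyclohept-2-en-1-one F1, with chlorine cis to the silyloxy group; the trans epimer is equilibrated with base and recycled. Grignard reagent 13 with CeCl3 should add anti to both chlorine and the silyloxy group (polar Felkin–Anh control) to give the C2-chloro analogue of 14, chlorohydrin F2. N-(Trimethylsilyl)imidazole gives the C2-chloro analogue of 15, silyl ether F3. SnCl4 under the conditions of step 11 should then give the 2β-chloro analogue of 16, chloro ketone F4. Zinc dust in acetic acid/THF removes the chlorine, and the fallback comes back to the route at 16.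

**Step 18.** The Mitsunobu displacement at C9 must enter from the concave α face next to the C7 isopropyl group, so elimination toward C10 or esterification with retention may compete.
Fallback: invert C9 by oxidation and reduction, then esterify with retention. It sets out from diol 25. Dess–Martin periodinane buffered with NaHCO3 (CH2Cl2, 0 °C) should give the 9-oxo compound F5, handled cold and neutral because it is a β-hydroxy and β,γ-unsaturated ketone. NaBH4 with CeCl3·7H2O in MeOH at −78 °C should deliver hydride from the convex β face to give the 9α-alcohol F6. Steglich esterification with acid 26 (DCC, DMAP, CH2Cl2) then comes back to the route at 27.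

**Step 9.** The organometallic reagent may show poor or reversed facial selectivity at the enone carbonyl. Poor selectivity costs only material, since the adducts are separable diastereomers; reversed selectivity would make the wrong C3 configuration the major one.
Fallback: use the other enantiomer of the enone and invert C9 afterwards. It sets out from racemate 3, whose (R)-acetate from step 2 is methanolysed (K2CO3, MeOH, 0 °C) to (R)-4-hydroxycyclohept-2-en-1-one F7. The conditions of steps 3–5 give in turn the (R)-silyl ether F8, the (R)-2-iodo enone F9 and the (R)-2-methyl enone F10. Addition of 13 with CeCl3, now syn to the silyloxy group, gives the (1S,4R)-adduct F11, which has the C3 configuration of 14. Bu4NF (THF) gives the (1S,4R)-diol F12. A Mitsunobu reaction at the secondary allylic alcohol (4-nitrobenzoic acid, PPh3, DIAD) gives the inverted (4S)-4-nitrobenzoate F13. K2CO3 in MeOH gives the (1S,4S)-diol F14. TIPSOTf (1.0 equiv) with 2,6-lutidine at −78 °C silylates only the secondary hydroxyl, and the fallback comes back to the route at 14.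

## Further compounds

F1 | step 11 | (4S,7R)-7-chloro-2-methyl-4-(triisopropylsilyloxy)cyclohept-2-en-1-one | O=C1C(C)=C[C@@H](O[Si](C(C)C)(C(C)C)C(C)C)CC[C@H]1Cl
F2 | step 11 | C2-chloro analogue of 14 (chlorine cis to both oxygens) | C1C[C@@H](Cl)[C@](O)(CCC(OCc2ccccc2)(OCc3ccccc3)C(C)C)C(C)=C[C@H]1O[Si](C(C)C)(C(C)C)C(C)C
F3 | step 11 | C2-chloro analogue of 15 | C1C[C@@H](Cl)[C@](O[Si](C)(C)C)(CCC(OCc2ccccc2)(OCc3ccccc3)C(C)C)C(C)=C[C@H]1O[Si](C(C)C)(C(C)C)C(C)C
F4 | step 11 | 2β-chloro analogue of 16 | C1[C@@H](Cl)C(=O)[C@]2(C)CC[C@](OCc3ccccc3)(C(C)C)[C@@H]2[C@@H](O[Si](C(C)C)(C(C)C)C(C)C)C1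
F5 | step 18 | (3S,4R,7S,8R)-7-hydroxy-3-isovaleryloxy-9-oxo compound | CC1=C[C@H](OC(=O)CC(C)C)[C@]2(C)CC[C@](O)(C(C)C)[C@@H]2C(=O)C1
F6 | step 18 | (3S,4R,7S,8S,9R)-3-isovaleryloxy-7,9-diol (9α-alcohol) | CC1=C[C@H](OC(=O)CC(C)C)[C@]2(C)CC[C@](O)(C(C)C)[C@@H]2[C@H](O)C1
F7 | step 9 | (R)-4-hydroxycyclohept-2-en-1-one | O=C1C=C[C@H](O)CCC1
F8 | step 9 | (R)-4-(triisopropylsilyloxy)cyclohept-2-en-1-one | O=C1C=C[C@H](O[Si](C(C)C)(C(C)C)C(C)C)CCC1
F9 | step 9 | (R)-2-iodo-4-(triisopropylsilyloxy)cyclohept-2-en-1-one | O=C1C(I)=C[C@H](O[Si](C(C)C)(C(C)C)C(C)C)CCC1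
F10 | step 9 | (R)-2-methyl-4-(triisopropylsilyloxy)cyclohept-2-en-1-one | O=C1C(C)=C[C@H](O[Si](C(C)C)(C(C)C)C(C)C)CCC1
F11 | step 9 | (1S,4R)-1-[3,3-bis(benzyloxy)-4-methylpentyl]-2-methyl-4-(triisopropylsilyloxy)cyclohept-2-en-1-ol | C1CC[C@](O)(CCC(OCc2ccccc2)(OCc3ccccc3)C(C)C)C(C)=C[C@@H]1O[Si](C(C)C)(C(C)C)C(C)C
F12 | step 9 | (1S,4R)-1-[3,3-bis(benzyloxy)-4-methylpentyl]-2-methylcyclohept-2-ene-1,4-diol | C1CC[C@](O)(CCC(OCc2ccccc2)(OCc3ccccc3)C(C)C)C(C)=C[C@@H]1O
F13 | step 9 | (1S,4S)-4-hydroxy-4-[3,3-bis(benzyloxy)-4-methylpentyl]-3-methylcyclohept-2-en-1-yl 4-nitrobenzoate | C1CC[C@](O)(CCC(OCc2ccccc2)(OCc3ccccc3)C(C)C)C(C)=C[C@H]1OC(=O)c4ccc(cc4)[N+](=O)[O-]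
F14 | step 9 | (1S,4S)-1-[3,3-bis(benzyloxy)-4-methylpentyl]-2-methylcyclohept-2-ene-1,4-diol | C1CC[C@](O)(CCC(OCc2ccccc2)(OCc3ccccc3)C(C)C)C(C)=C[C@H]1O
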